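**Retrosynthetic overview**
1. The last operation removes six benzyl ethers and one cyclic carbonate from a fully protected dimer.
2. The interflavan C4(upper)–C6(lower) bond comes from Friedel–Crafts capture of a 3-deoxyflavan-4-yl cation, anti to its 2-aryl group (2,4-trans).
3. Key disconnection, lower-unit C3–O and C4–O: a bromonium/CO2 relay places both oxygens on the alkene face of a (2S)-flav-3-ene that is syn to the 2-aryl group, giving the all-cis carbonate.
4. Both halves come from one (2S,4S)-flavan-4-ol. Its ring C is closed at O1–C2 by oxa-Michael addition of a 2'-hydroxychalcone, and the reversibility of that C–O bond lets a transfer hydrogenation fix C2 by dynamic kinetic resolution.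
5. Ring order: rings A and B are bought (gallacetophenone, 4-(benzyloxy)benzaldehyde). Ring C is made first, as the same material for both units, then the dioxolanone on the lower ring C, then the two units are joined.

Assumption: flavan (2-arylchroman) numbering is used for both units. "Upper" is the 3-deoxyflavan unit and "lower" is the flavan-3,4-diol unit. α is the ring C face that carries the C2 aryl group and β is the opposite face.

**Step 1**
Reactants: 1 gallacetophenone (1-(2,3,4-trihydroxyphenyl)ethanone)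
Product: 2 1-[3,4-bis(benzyloxy)-2-hydroxyphenyl]ethanone
Conditions: BnBr (2.1 equiv), K2CO3 (2.2 equiv), acetone, reflux, 12 h
Reagents that add atoms: benzyl bromide, BrCc1ccccc1
Why: Williamson etherification, in which the 2-OH is hydrogen-bonded to the ketone and is the least acidic and least nucleophilic phenol, so two equivalents of BnBr alkylate only O3 and O4; no stereocenter is formed.

**Step 2**
Reactants: 2 1-[3,4-bis(benzyloxy)-2-hydroxyphenyl]ethanone; 3 4-(benzyloxy)benzaldehyde
Product: 5 rac-7,8-bis(benzyloxy)-2-[4-(benzyloxy)phenyl]chroman-4-one, via chalcone 4 (not isolated)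
Conditions: KOH (3 equiv), EtOH, 25 °C, 24 h; then AcOH (3 equiv), reflux, 24 h
Reagents that add atoms: none
Why: Claisen–Schmidt aldol condensation gives the (E)-chalcone, and after neutralisation the acetate buffer drives the 6-endo-trig oxa-Michael closure of the free 2'-OH onto the β-carbon, forming the O1–C2 bond of ring C; C2 is left racemic because step 3 corrects it.

**Step 3**
Reactants: 5 rac-7,8-bis(benzyloxy)-2-[4-(benzyloxy)phenyl]chroman-4-one
Product: 6 (2S,4S)-7,8-bis(benzyloxy)-2-[4-(benzyloxy)phenyl]chroman-4-ol (2,4-cis)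
Conditions: RuCl[(S,S)-TsDPEN](p-cymene) (2 mol %), HCO2H (3 equiv), DBU (3.5 equiv), MeCN, 40 °C, 24 h
Reagents that add atoms: none
Why: Noyori–Ikariya asymmetric transfer hydrogenation run as a dynamic kinetic resolution, in which DBU interconverts the enantiomers of 5 by E1cB opening to 4 and oxa-Michael reclosure of O1–C2, while the (S,S)-catalyst reduces only the matched (2S)-ketone at a useful rate and delivers hydride to the β face, so C2 (S) and C4 (S, OH cis to the aryl group) are set together.

**Step 4**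
Reactants: 6 (2S,4S)-7,8-bis(benzyloxy)-2-[4-(benzyloxy)phenyl]chroman-4-ol
Product: 7 (2S)-7,8-bis(benzyloxy)-2-[4-(benzyloxy)phenyl]-2H-chromene
Conditions: Ph2S[OC(CF3)2Ph]2 (Martin sulfurane, 1.2 equiv), CH2Cl2, −20 °C to rt, 1 h, dark
Reagents that add atoms: none
Why: Martin sulfurane dehydration, in which the benzylic alkoxysulfonium ion loses a C3 proton to the fluoroalkoxide under neutral aprotic conditions, so the acid-labile allylic and benzylic O1–C2 bond is never ionised and C2 keeps its configuration (the C4 stereocenter is deleted).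

**Step 5 (key step)**
Reactants: 7 (2S)-7,8-bis(benzyloxy)-2-[4-(benzyloxy)phenyl]-2H-chromene
Product: 9 (2R,3S,4R)-7,8-bis(benzyloxy)-2-[4-(benzyloxy)phenyl]chroman-3,4-diyl carbonate (all-cis), via bromohydrin 8 (not isolated)
Conditions: NBS (1.05 equiv), MeCN/H2O 9:1, −10 °C, 30 min; evaporate; then Cs2CO3 (2.5 equiv), CO2 (1 atm), DMF, 40 °C, 12 h
Reagents that add atoms: water, O; carbon dioxide, O=C=O; N-bromosuccinimide, O=C1CCC(=O)N1Br (its bromine stays only in 8)
Why: Proposed new method: a bromonium-relayed carboxylative syn-dioxygenation that puts both oxygens on the alkene face syn to the C2 aryl group, a face that OsO4 or a peracid does not reach: NBS attacks the electron-rich C3=C4 bond anti to the α-aryl group (3β-Br), water opens the bromonium ion at benzylic C4 from the α face to give the all-equatorial trans,trans-bromohydrin 8 (kinetic and thermodynamic product, since C4 can re-ionise), the C4 alkoxide takes up CO2, and the carbonate oxygen displaces the 3β-bromide from the α face in a 5-exo-tet SN2 step with inversion, so C3 and C4 both end with α C–O bonds cis to the aryl group; anti E2 loss of HBr is blocked because C2 and C4 carry no α hydrogen, and an α-epoxide formed by direct closure would be carried to the same cis-carbonate by bromide-assisted CO2 insertion; the closest known reaction types are the Woodward cis-hydroxylation (hindered-face cis-diol through a cyclic acyloxonium ion) and the base-mediated conversion of simple halohydrins and CO2 into cyclic carbonates, neither shown on a 2-aryl-2H-chromene or used for contra-steric control with CO2 as the tether.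

**Step 6**
Reactants: 6 (2S,4S)-7,8-bis(benzyloxy)-2-[4-(benzyloxy)phenyl]chroman-4-ol; 9 all-cis chroman-3,4-diyl carbonate
Product: 10 hexa-O-benzyl dimer carbonate (C4β of the upper (2S)-flavan bonded to C6 of 9; upper unit 2,4-trans; lower unit all-cis 3,4-carbonate)
Conditions: 9 (2 equiv, excess recovered), BF3·OEt2 (20 mol %), 4 Å MS, CH2Cl2, −40 °C, 6 added over 2 h
Reagents that add atoms: none
Why: Friedel–Crafts benzylation by a flavan-4-yl cation, in which 6, having no C3 oxygen, ionises far more easily than the tethered electron-poor carbonate of 9, C6 of 9 (ortho to 7-OBn, para to O1) is its most nucleophilic carbon, and the arene attacks the half-chair cation (2-aryl equatorial) along the pseudo-axial line on the β face anti to the aryl group, setting the upper C4 as 2,4-trans.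

**Step 7**
Reactants: 10 hexa-O-benzyl dimer carbonate
Product: 12 (2R,3R,4R)-6-[(2S,4S)-7,8-dihydroxy-2-(4-hydroxyphenyl)chroman-4-yl]-2-(4-hydroxyphenyl)chroman-3,4,7,8-tetraol (CNP0209379.1), via hexabenzyl diol 11 (not isolated)
Conditions: K2CO3 (10 mol %), MeOH/THF 1:1, rt, 1 h; AcOH (20 mol %); then H2 (1 atm), Pd(OH)2/C, rt, 3 h, stopped at six equivalents of uptake
Reagents that add atoms: none
Why: Base-catalysed transesterification cleaves the carbonate at its acyl C–O bonds (no stereocenter touched) and must come first because a benzylic carbonate would itself be hydrogenolysed at C4, after which neutral hydrogenolysis removes the six aryl benzyl ethers much faster than it attacks the free secondary C4–OH or the O1–C2 bonds.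

**Compound list**
1 | gallacetophenone, 1-(2,3,4-trihydroxyphenyl)ethanone | CC(=O)c1ccc(O)c(O)c1O | starting material
2 | 1-[3,4-bis(benzyloxy)-2-hydroxyphenyl]ethanone | CC(=O)c1ccc(OCc2ccccc2)c(OCc2ccccc2)c1O | intermediate
3 | 4-(benzyloxy)benzaldehyde | O=Cc1ccc(OCc2ccccc2)cc1 | starting material
4 | (E)-1-[3,4-bis(benzyloxy)-2-hydroxyphenyl]-3-[4-(benzyloxy)phenyl]prop-2-en-1-one | O=C(/C=C/c1ccc(OCc2ccccc2)cc1)c1ccc(OCc2ccccc2)c(OCc2ccccc2)c1O | intermediate
5 | rac-7,8-bis(benzyloxy)-2-[4-(benzyloxy)phenyl]chroman-4-one (racemic, C2 undefined) | O=C1CC(c2ccc(OCc3ccccc3)cc2)Oc2c1ccc(OCc1ccccc1)c2OCc1ccccc1 | intermediate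
6 | (2S,4S)-7,8-bis(benzyloxy)-2-[4-(benzyloxy)phenyl]chroman-4-ol (2α-aryl, 4α-OH) | O(Cc1ccccc1)c1ccc([C@@H]2C[C@H](O)c3ccc(OCc4ccccc4)c(OCc4ccccc4)c3O2)cc1 | intermediate
7 | (2S)-7,8-bis(benzyloxy)-2-[4-(benzyloxy)phenyl]-2H-chromene | O(Cc1ccccc1)c1ccc([C@@H]2C=Cc3ccc(OCc4ccccc4)c(OCc4ccccc4)c3O2)cc1 | intermediate
8 | (2R,3S,4R)-7,8-bis(benzyloxy)-2-[4-(benzyloxy)phenyl]-3-bromochroman-4-ol (2α-aryl, 3β-Br, 4α-OH) | O(Cc1ccccc1)c1ccc([C@@H]2[C@@H](Br)[C@H](O)c3ccc(OCc4ccccc4)c(OCc4ccccc4)c3O2)cc1 | intermediate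
9 | (2R,3S,4R)-7,8-bis(benzyloxy)-2-[4-(benzyloxy)phenyl]chroman-3,4-diyl carbonate (2α-aryl, 3α-O, 4α-O) | O(Cc1ccccc1)c1ccc([C@@H]2[C@@H]3OC(=O)O[C@@H]3c5ccc(OCc4ccccc4)c(OCc4ccccc4)c5O2)cc1 | intermediate
10 | hexa-O-benzyl dimer carbonate: upper (2S)-flavan, 4β-linked (2,4-trans) to C6 of the lower all-cis 3,4-carbonate | O(Cc7ccccc7)c1ccc([C@@H]2C[C@@H](c3cc4c(c(OCc7ccccc7)c3OCc7ccccc7)O[C@H](c5ccc(OCc7ccccc7)cc5)[C@@H]8OC(=O)O[C@@H]84)c6ccc(OCc7ccccc7)c(OCc7ccccc7)c6O2)cc1 | intermediate
11 | hexa-O-benzyl dimer diol: as 10 with a free (2R,3R,4R) all-cis 3,4-diol in the lower unit | O(Cc7ccccc7)c1ccc([C@@H]2C[C@@H](c3cc4c(c(OCc7ccccc7)c3OCc7ccccc7)O[C@H](c5ccc(OCc7ccccc7)cc5)[C@H](O)[C@@H]4O)c6ccc(OCc7ccccc7)c(OCc7ccccc7)c6O2)cc1 | intermediate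
12 | (2R,3R,4R)-6-[(2S,4S)-7,8-dihydroxy-2-(4-hydroxyphenyl)chroman-4-yl]-2-(4-hydroxyphenyl)chroman-3,4,7,8-tetraol | Oc1ccc([C@@H]2C[C@@H](c3cc4c(c(O)c3O)O[C@H](c3ccc(O)cc3)[C@H](O)[C@@H]4O)c3ccc(O)c(O)c3O2)cc1 | target

**Step count**
Total steps: 7. Longest linear sequence: 7 (1 → 2 → 5 → 6 → 7 → 9 → 10 → 12). Compound 6 enters twice, as the precursor of 7 and as the electrophile of step 6.

**Three steps most likely to fail**

(a) Step 5, the new step.
- Risks: NBS may brominate ring A. Some cis-bromohydrin cannot close. The 4-(benzyloxy)phenyl group, which lies anti to the C3–Br bond, may shift from C2 to C3. Residual water may hydrolyse an epoxide to the 3,4-trans diol.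
- Fallback (known chemistry): it sets out from 7 and comes back at 9. It is a Woodward cis-hydroxylation followed by carbonylation. I2 and AgOAc in AcOH give the 3β-iodo-4α-acetate F1. Heating this with a second equivalent of AgOAc in wet AcOH takes it through the α-face acetoxonium ion to the all-cis 3-acetate-4-ol F2. K2CO3 in MeOH then gives tri-O-benzylteracacidin F3, and 1,1'-carbonyldiimidazole in CH2Cl2 closes it to 9.

(b) Step 6.
- Risks: ring A of a second molecule of 6, or of product 10, is about as nucleophilic as 9, so oligomers can form. The trans:cis ratio may also be modest.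
- Fallback: it sets out from 6 (with 9) and comes back at 12. It uses a removable bromine cap on the electrophile. NBS in CH2Cl2 at −78 °C brominates C6 of 6 to give the 6-bromoflavan-4-ol F4, which can no longer act as a nucleophile. Equimolar coupling with 9 under BF3·OEt2 gives the bromo dimer carbonate F5. K2CO3 in MeOH gives the bromo dimer diol F6. Hydrogenation over Pd(OH)2/C with NaOAc then removes the bromine together with the six benzyl groups to give 12.

(c) Step 3.
- Risks: racemisation of 5 may be slower than reduction, in which case the reaction stalls at 50 % as a plain kinetic resolution. The ruthenium hydride may also reduce chalcone 4.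
- Fallback: it sets out from 2 and comes back at 6. C2 is set by asymmetric conjugate arylation instead. Heating 2 with N,N-dimethylformamide dimethyl acetal gives the enaminone F7, and HCl in CH2Cl2 closes it to 7,8-bis(benzyloxy)chromone F8. Pd(OCOCF3)2, with the t-BuPyOx enantiomer that leads to the 2S product, adds 4-(benzyloxy)phenylboronic acid to give the (2S)-flavanone F9. NaBH4 in MeOH/THF at 0 °C reduces this from the β face to 6.

**Further compounds**
F1 | step 5 | 7,8-bis(benzyloxy)-2α-[4-(benzyloxy)phenyl]-3β-iodochroman-4α-yl acetate | O(Cc1ccccc1)c1ccc([C@@H]2[C@@H](I)[C@H](OC(C)=O)c5ccc(OCc4ccccc4)c(OCc4ccccc4)c5O2)cc1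
F2 | step 5 | 7,8-bis(benzyloxy)-2α-[4-(benzyloxy)phenyl]-4α-hydroxychroman-3α-yl acetate | O(Cc1ccccc1)c1ccc([C@@H]2[C@H](OC(C)=O)[C@H](O)c5ccc(OCc4ccccc4)c(OCc4ccccc4)c5O2)cc1
F3 | step 5 | (2R,3R,4R)-7,8-bis(benzyloxy)-2-[4-(benzyloxy)phenyl]chroman-3,4-diol (tri-O-benzylteracacidin) | O(Cc1ccccc1)c1ccc([C@@H]2[C@H](O)[C@H](O)c5ccc(OCc4ccccc4)c(OCc4ccccc4)c5O2)cc1
F4 | step 6 | (2S,4S)-7,8-bis(benzyloxy)-2-[4-(benzyloxy)phenyl]-6-bromochroman-4-ol | O(Cc1ccccc1)c1ccc([C@@H]2C[C@H](O)c3cc(Br)c(OCc4ccccc4)c(OCc4ccccc4)c3O2)cc1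
F5 | step 6 | analogue of 10 with bromine at C6 of the upper unit | O(Cc7ccccc7)c1ccc([C@@H]2C[C@@H](c3cc4c(c(OCc7ccccc7)c3OCc7ccccc7)O[C@H](c5ccc(OCc7ccccc7)cc5)[C@@H]8OC(=O)O[C@@H]84)c6cc(Br)c(OCc7ccccc7)c(OCc7ccccc7)c6O2)cc1
F6 | step 6 | analogue of 11 with bromine at C6 of the upper unit | O(Cc7ccccc7)c1ccc([C@@H]2C[C@@H](c3cc4c(c(OCc7ccccc7)c3OCc7ccccc7)O[C@H](c5ccc(OCc7ccccc7)cc5)[C@H](O)[C@@H]4O)c6cc(Br)c(OCc7ccccc7)c(OCc7ccccc7)c6O2)cc1
F7 | step 3 | (E)-1-[3,4-bis(benzyloxy)-2-hydroxyphenyl]-3-(dimethylamino)prop-2-en-1-one | CN(C)/C=C/C(=O)c1ccc(OCc2ccccc2)c(OCc2ccccc2)c1O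
F8 | step 3 | 7,8-bis(benzyloxy)-4H-chromen-4-one | O=c1ccoc2c1ccc(OCc1ccccc1)c2OCc1ccccc1
F9 | step 3 | (2S)-7,8-bis(benzyloxy)-2-[4-(benzyloxy)phenyl]chroman-4-one | O(Cc1ccccc1)c1ccc([C@@H]2CC(=O)c3ccc(OCc4ccccc4)c(OCc4ccccc4)c3O2)cc1
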